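**Retrosynthetic overview**

The target is a 20-membered diaryl ether cyclophane: ring A (a 5-alkylresorcinol, bridged meta to the ether oxygen) and ring B (a 2-aryloxy-5-alkylresorcinol, bridged para to the ether oxygen) are joined by the ether O and by a (CH2)12 bridge, numbered C1 (on ring B) to C12 (on ring A).
Enabling feature: C6–C7 is the exact midpoint of this bridge, so disconnecting it leaves the same six-carbon arm on ring A and on ring B. The bond is therefore made as C6=C7 by ring-closing metathesis of two identical hept-6-enyl arms (one sacrificial carbon each, expelled as ethene) and saturated by the same ruthenium charge under H2.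
Because the arms are identical, both are attached in one twofold Kumada–Corriu coupling to a dibromo diaryl ether, which comes from a Chan–Evans–Lam coupling of two purchased arenes; the hindered 2,6-dioxygenated ether is in place before any ring is formed.
Ring order: rings A and B are bought; the macrocycle is the only ring made (step 3); global O-demethylation finishes the synthesis.

Key step: step 3

Remark: the target has no stereocentre; the E/Z geometry at C6=C7 of intermediate 7 is left uncontrolled because the double bond is hydrogenated in the same operation (the E isomer is drawn); compounds 1, 2 and 4 are taken as purchasable.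

**Route**

Step 1
Reactants: 1 4-bromo-2,6-dimethoxyphenol; 2 (3-bromo-5-methoxyphenyl)boronic acid
Product: 3 5-bromo-2-(3-bromo-5-methoxyphenoxy)-1,3-dimethoxybenzene
Conditions: Cu(OAc)2 (20 mol %), pyridine, 4 Å MS, CH2Cl2, O2 (1 atm), rt
Reagents that add atoms: none
Why: Chan–Evans–Lam oxidative C–O coupling (transmetalation of the boronic acid to divalent copper, oxidation, C–O reductive elimination) runs at room temperature, where neither aryl bromide reacts, and this reaction type accepts di-ortho-substituted phenols, so the hindered ether oxygen should be installed with both cross-coupling handles intact.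

Step 2
Reactants: 3 5-bromo-2-(3-bromo-5-methoxyphenoxy)-1,3-dimethoxybenzene; 4 7-bromohept-1-ene
Product: 6 5-(hept-6-en-1-yl)-2-[3-(hept-6-en-1-yl)-5-methoxyphenoxy]-1,3-dimethoxybenzene, via hept-6-en-1-ylmagnesium bromide 5 (not isolated)
Conditions: 4 (3 equiv), Mg, THF, rt; then 3, PdCl2(dppf) (5 mol %), THF, 0 °C to 50 °C
Reagents that add atoms: none
Why: Twofold Kumada–Corriu sp2–sp3 cross-coupling should replace both aryl bromides by the same hept-6-enyl arm in one operation, since the wide bite angle of dppf favours reductive elimination over β-hydride elimination and the methyl ethers, the diaryl ether and the remote terminal alkenes are inert to the Grignard reagent.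

Step 3
Reactants: 6 5-(hept-6-en-1-yl)-2-[3-(hept-6-en-1-yl)-5-methoxyphenoxy]-1,3-dimethoxybenzene
Product: 8 saturated macrocycle tri-O-methyl ether, via macrocyclic alkene 7 (not isolated)
Conditions: RuCl2(=CHPh)(PCy3)(SIMes) (second-generation Grubbs catalyst, 5 mol %), toluene (2 mM), 60 °C, Ar sparge; then concentrate to about 0.05 M, MeOH, Et3N, H2 (5 atm), 60 °C, same flask
Reagents that add atoms: none
Why: The ruthenium benzylidene initiates on one terminal alkene and the resulting alkylidene takes up the other one through a ruthenacyclobutane ([2+2] cycloaddition and cycloreversion), expelling ethene and forming C6=C7; under H2 in the presence of MeOH and Et3N the same ruthenium charge is converted into hydride species that saturate this double bond, so one operation should deliver the complete 20-membered skeleton with its all-methylene bridge. The closest known reaction type is macrocyclic ring-closing metathesis of an α,ω-diene run in tandem with ruthenium hydride hydrogenation. The only ring closed is the 20-membered ansa ring, by end-to-end macrocyclisation between the two internal vinyl carbons, C6 of the ring B arm and C7 of the ring A arm. No stereocentre is formed, and the E/Z geometry of C6=C7 is erased by the hydrogenation. The step needs ring closure to win over acyclic diene metathesis oligomerisation and needs the terminal double bonds to stay in place until closure: the first is secured by high dilution, by the reversibility of metathesis (oligomers are cut back to the unstrained ring while ethene is swept out) and by the bent diaryl ether hinge (C–O–C near 118°, meta exit on ring A, para exit on ring B) that lets two identical, unbranched, equally reactive arms meet, the second by admitting hydrogen and base only after ring closure is complete. The aryl methyl ethers and the diaryl ether are inert to both catalytic cycles.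

Step 4
Reactants: 8 saturated macrocycle tri-O-methyl ether
Product: 9 target triol
Conditions: BBr3 (6 equiv), CH2Cl2, −78 °C to rt; then H2O
Reagents that add atoms: none
Why: Lewis acid-mediated O-demethylation (coordination of BBr3 to each methoxy oxygen followed by bromide attack on the methyl group) should unmask all three phenols at once, the diaryl ether offering no sp3 carbon for bromide attack and the saturated bridge being inert.

**Compound list**

1 | 4-bromo-2,6-dimethoxyphenol | COc1cc(Br)cc(OC)c1O | starting material
2 | (3-bromo-5-methoxyphenyl)boronic acid | COc1cc(Br)cc(B(O)O)c1 | starting material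
3 | 5-bromo-2-(3-bromo-5-methoxyphenoxy)-1,3-dimethoxybenzene | COc1cc(Br)cc(Oc2c(OC)cc(Br)cc2OC)c1 | intermediate
4 | 7-bromohept-1-ene | C=CCCCCCBr | starting material
5 | hept-6-en-1-ylmagnesium bromide | C=CCCCCC[Mg]Br | intermediate
6 | 5-(hept-6-en-1-yl)-2-[3-(hept-6-en-1-yl)-5-methoxyphenoxy]-1,3-dimethoxybenzene | COc1cc(CCCCCC=C)cc(Oc2c(OC)cc(CCCCCC=C)cc2OC)c1 | intermediate
7 | macrocyclic alkene: 20-membered cyclophane of 5-methoxy-1,3-phenylene (ring A), ether O, 2,6-dimethoxy-1,4-phenylene (ring B, O on C1) and a twelve-carbon bridge with a C6=C7 double bond; E/Z mixture, E isomer drawn | COc1cc2cc(c1)Oc1c(OC)cc(cc1OC)CCCCC/C=C/CCCCC2 | intermediate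
8 | saturated macrocycle tri-O-methyl ether: as 7 but with a (CH2)12 bridge | COc1cc2cc(c1)Oc1c(OC)cc(cc1OC)CCCCCCCCCCCC2 | intermediate
9 | target triol: 20-membered cyclophane of 5-hydroxy-1,3-phenylene (ring A), ether O, 2,6-dihydroxy-1,4-phenylene (ring B, O on C1) and a (CH2)12 bridge | Oc1cc2cc(c1)Oc1c(O)cc(cc1O)CCCCCCCCCCCC2 | target

**Step count and risks**

Total step count: 4. Longest linear sequence: 4 steps (1 to 3 to 6 to 8 to 9).

Steps most likely to fail:

Step 3. Intermolecular acyclic diene metathesis may outrun ring closure, or a terminal double bond may migrate under ruthenium hydride before closure, which would excise an extra carbon and contract the bridge. The fallback sets out from compound 6 and replaces metathesis by a reductive carbonyl coupling that joins the same two carbons. Ozonolysis of both terminal alkenes (O3, CH2Cl2/MeOH, −78 °C; then Me2S) should give the dialdehyde 6-{4-[3-methoxy-5-(6-oxohexyl)phenoxy]-3,5-dimethoxyphenyl}hexanal F1. Intramolecular McMurry coupling on low-valent titanium (TiCl3(DME)1.5, Zn–Cu couple, DME, reflux, slow addition) should then close the ring to alkene 7 without any possibility of olefin migration. Hydrogenation of 7 (H2, Pd/C, EtOAc) brings the sequence back to the route at compound 8.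

Step 1. The electron-rich, di-ortho-substituted phenol may be oxidised by divalent copper and oxygen, and protodeboronation or homocoupling of the boronic acid may outpace the slow C–O bond formation at the hindered oxygen. The fallback sets out from compounds 2 and 1 and uses a metal-free aryl transfer from trivalent iodine. 4-Iodoanisole (COc1ccc(I)cc1) is oxidised with mCPBA in the presence of BF3·OEt2 (CH2Cl2, 0 °C to rt) and treated in the same flask with boronic acid 2 to give (3-bromo-5-methoxyphenyl)(4-methoxyphenyl)iodonium tetrafluoroborate F2. Reaction of F2 with the potassium phenoxide of 1 (t-BuOK, THF, rt) should transfer the more electron-poor 3-bromo-5-methoxyphenyl group by ligand coupling, a process that tolerates di-ortho-substituted phenols, and comes back to the route at compound 3.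

Step 2. β-Hydride elimination from the alkylpalladium intermediate may lead to reduction of a C–Br bond or to isomerised arms, and the sequence may stall after the first coupling. The fallback sets out from compound 3 and changes the nucleophile to a borane made by hydroboration. Hepta-1,6-diene (C=CCCCC=C, fivefold excess) and 9-BBN (THF, 0 °C to rt) should give 9-(hept-6-en-1-yl)-9-borabicyclo[3.3.1]nonane F3. Twofold B-alkyl Suzuki–Miyaura coupling of F3 with 3 (PdCl2(dppf), K3PO4, THF/DMF/H2O, 60 °C) comes back to the route at compound 6.

**Further compounds**

F1 | step 3 | 6-{4-[3-methoxy-5-(6-oxohexyl)phenoxy]-3,5-dimethoxyphenyl}hexanal | COc1cc(CCCCCC=O)cc(Oc2c(OC)cc(CCCCCC=O)cc2OC)c1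
F2 | step 1 | (3-bromo-5-methoxyphenyl)(4-methoxyphenyl)iodonium tetrafluoroborate | COc1ccc([I+]c2cc(Br)cc(OC)c2)cc1.F[B-](F)(F)F
F3 | step 2 | 9-(hept-6-en-1-yl)-9-borabicyclo[3.3.1]nonane | C=CCCCCCB1C2CCCC1CCC2
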